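The readings are calculated from invented constants, and the scatter is random.

- The question is how much target each flask holds at 1.5 h, and the flasks differ in the starting material charged.

1. the flasks put in order of amount of target, in percent of the starting material charged, best first, at 1.5 h (theta / beta / delta / alpha / eta)
2. the amount of target, in percent of the starting material charged of the flask you put first, at 1.5 h
3. the amount of target, in percent of the starting material charged of the flask you put last, at 1.5 h

| flask | starting material | remark | time |
|---|---|---|---|
| spring | 0.029 M | run made earlier |  |
| noon | 0.11 M | run made earlier |  |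
| autumn | 0.41 M | run made earlier |  |
| theta | 0.030 M |  | 1.5 h |
| beta | 0.40 M |  | 1.5 h |
| delta | 0.060 M |  | 1.5 h |
| alpha | 0.30 M |  | 1.5 h |
| eta | 0.10 M |  | 1.5 h |

| run | time / min | target / % | starting material / % |
|---|---|---|---|
| spring | 10.0 | 18 | 58 |
| spring | 20.0 | 20 | 48 |
| spring | 25.0 | 23 | 42 |
| spring | 40.0 | 20 | 41 |
| spring | 50.0 | 23 | 40 |
| noon | 4.00 | 32 | 52 |
| noon | 12.0 | 42 | 32 |
| noon | 20.0 | 45 | 26 |
| noon | 30.0 | 47 | 24 |
| noon | 50.0 | 48 | 23 |
| autumn | 10.0 | 77 | 14 |
| autumn | 20.0 | 82 | 9 |
| autumn | 25.0 | 83 | 10 |
| autumn | 40.0 | 85 | 7 |
| autumn | 50.0 | 85 | 8 |

(scatter of a reading: 1.5 percentage points)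

- a species is counted by the starting material in it: one target or crystals or isomer of the product counts as two
- amounts and yields of target count crystals too
- given per volume of solution although it is solid: crystals
- the numbers in the tables scatter by 1.5 percentage points (one standard deviation)
- what may be going on: starting material <-> dormant form; crystals <-> target; 2 starting material <-> target; target <-> isomer of the product

- Noon and autumn read level by their last readings, yet the free starting material reads 0.0253 M and 0.0328 M in charges 3.73 times apart. This points to crystals holding dissolved target at its solubility limit.
- Noon's last reading leaves 0.0572 M of its charge outside target. This reading is taken as the solution toll, the charge that a levelled-off flask with crystals keeps outside target.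
- Autumn reads 0.0615 M, but the scatter weighs more on its larger charge, so noon's value is carried. With crystals present, the target share is then one minus the toll over the charged c(starting material).
- Eta looks like noon, but this reckoning gives it 42.8% against noon's reading of 48%. The toll takes 57.2% of eta's charge, a larger share than the 52.0% of noon's.
- The toll takes 14.3% of beta's charge, so this reckoning gives beta 85.7% and gives alpha 80.9%.
- At the dilute end, theta's charge is smaller than the toll, so the rule fails and theta should stay dissolved, near spring's 23%.
- Delta's rule value of 4.67% lies below that reading, so delta is placed on the dissolved branch, between theta and eta.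
- The forecast gives beta > alpha > eta > delta > theta, with beta at 85.5% (83% to 88%) and theta at 22% (19.5% to 25%), on the ground that “above a threshold, all extra material ends up as crystals”.
- The flasks give beta > alpha > eta > delta > theta, with beta at 86.1% and theta at 24.5%. Theta's target at 1.5 h has moved by 5 points once its charge is raised to 0.0467 M, with the time held.

    starting material ⇌ dormant form (K = 0.561, k = 0.0342 min⁻¹)
    crystals ⇌ target, rate k2*(cs2 - [target]) while solid is left; crystals form when [target] > cs2 (solubility = 15.0 mM, k = 10.4 min⁻¹)
    2 starting material ⇌ target (K = 27.2 M⁻¹, k = 0.792 M⁻¹ min⁻¹)
    target ⇌ isomer of the product (K = 0.567, k = 0.0619 min⁻¹)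

- For a further flask charged with 0.12 M, the toll gives 52.3%. At 1.50 h that flask holds 54.6% target, with crystals of 29.6% counted in it.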